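The benzene ring of the target is traced back to a saturated six-membered ring that is oxidized only at the end. The key step exploits the contiguous pattern C1 (ester), C2 (oxygen), C3 (oxygen) of that ring: it is the pattern of a cyclohexanone β-keto ester whose free α′-methylene C3 takes up oxygen. In one operation, catalytic iodine in dimethyl sulfoxide should form the C3–O bond and dehydrogenate the ring to the unprotected catechol, so the target itself is the product. The precursor is racemic 16-methylheptadecyl 2-oxocyclohexane-1-carboxylate, assembled in two steps by an alkyl–alkyl coupling and an ester exchange.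

Key step: step 3

Remark: the target has no stereocenter and no stereogenic double bond; 5, 7, 8 and 9 are racemates or diastereomer mixtures whose stereocenters end as aromatic carbons, and the oxygen atom introduced at C3 is taken to come from dimethyl sulfoxide.

Step 1
Reactants: 1 12-bromododecan-1-ol; 2 1-bromo-4-methylpentane
Product: 4 16-methylheptadecan-1-ol, via (4-methylpentyl)magnesium bromide 3 (not isolated)
Conditions: 2 (2.6 equiv), Mg, THF, 45 °C; then 1, Li2CuCl4 (3 mol%), THF, −20 °C → rt; aq NH4Cl
Reagents that add atoms: none
Why: Kochi-type copper-catalysed sp3–sp3 cross-coupling of a primary alkyl Grignard reagent with a primary alkyl bromide, in which the first equivalent of 3 deprotonates the hydroxyl so that no protecting group is needed; no stereocenter is formed.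

Step 2
Reactants: 4 16-methylheptadecan-1-ol; 5 ethyl 2-oxocyclohexane-1-carboxylate (racemic)
Product: 7 16-methylheptadecyl 2-oxocyclohexane-1-carboxylate (racemic), via 2-(oxomethylidene)cyclohexan-1-one 6 (not isolated)
Conditions: 5 (1.5 equiv), DMAP (20 mol%), toluene, reflux, 4 Å MS in a Soxhlet head (−EtOH); 1 M HCl wash; excess 5 removed by Kugelrohr distillation
Reagents that add atoms: none
Why: DMAP-catalysed transesterification of an enolizable β-keto ester, in which loss of ethanol from 5 gives the acylketene 6 that the primary alcohol 4 traps while removal of ethanol drives the exchange; C1 stays racemic because it epimerizes through the enol.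

Step 3
Reactants: 7 16-methylheptadecyl 2-oxocyclohexane-1-carboxylate (racemic)
Product: 10 Gentiside D (16-methylheptadecyl 2,3-dihydroxybenzoate), via 3-iodo keto ester 8 (not isolated), via 2,3-dioxo ester 9 (not isolated)
Conditions: I2 (20 mol%), DMSO (PhCl as cosolvent if 7 does not dissolve), 80 °C then 100 °C, N2 sweep; aq Na2S2O3
Reagents that add atoms: dimethyl sulfoxide CS(C)=O
Why: Proposed new method: iodine should iodinate the enol of 7, and the secondary C3 iodide 8 should be displaced by the oxygen of DMSO and collapse with loss of Me2S (Kornblum oxidation) to the 1,2-dione 9, which creates the C3–O bond; one further iodination and loss of HI, then enolization, should give the catechol, DMSO turning each HI back into I2 (three DMSO used per molecule). The closest known reaction type is the I2-catalysed conversion of cyclohexanones, 2-substituted ones included, into catechols in DMSO, which has not been shown for 2-alkoxycarbonylcyclohexanones. No ring is closed and no stereocenter is set, since the stereocenters of 7, 8 and 9 end as ring sp2 carbons. The step needs oxygen to enter at C3 and not at C1: an iodide at C1 is tertiary, cannot become a carbonyl and gives its iodine back to iodide or to another enol, the same halogen walk that takes bromine from C1 to the α′ carbon when 2-alkoxycarbonylcyclohexanones are brominated. The substrate is freed of DMAP beforehand and the oxygenation is run at 80 °C before heating to 100 °C, so that base- or heat-driven loss of HI from the C1 iodide, the way to the salicylate, stays slow.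

Compound list
1 | 12-bromododecan-1-ol | OCCCCCCCCCCCCBr | starting material
2 | 1-bromo-4-methylpentane | CC(C)CCCBr | starting material
3 | (4-methylpentyl)magnesium bromide | CC(C)CCC[Mg]Br | intermediate
4 | 16-methylheptadecan-1-ol | CC(C)CCCCCCCCCCCCCCCO | intermediate
5 | ethyl 2-oxocyclohexane-1-carboxylate (racemic) | CCOC(=O)C1CCCCC1=O | starting material
6 | 2-(oxomethylidene)cyclohexan-1-one (acylketene) | O=C=C1CCCCC1=O | intermediate
7 | 16-methylheptadecyl 2-oxocyclohexane-1-carboxylate (racemic, partly enolized) | CC(C)CCCCCCCCCCCCCCCOC(=O)C1CCCCC1=O | intermediate
8 | 16-methylheptadecyl 3-iodo-2-oxocyclohexane-1-carboxylate (racemic mixture of diastereomers) | CC(C)CCCCCCCCCCCCCCCOC(=O)C1CCCC(I)C1=O | intermediate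
9 | 16-methylheptadecyl 2,3-dioxocyclohexane-1-carboxylate (racemic, drawn as the diketo form) | CC(C)CCCCCCCCCCCCCCCOC(=O)C1CCCC(=O)C1=O | intermediate
10 | Gentiside D, 16-methylheptadecyl 2,3-dihydroxybenzoate (achiral) | CC(C)CCCCCCCCCCCCCCCOC(=O)c1cccc(O)c1O | target

Total step count: 3
Longest linear sequence: 3 steps (1 or 2 → 4 → 7 → 10)

Steps most likely to fail

1. Step 3 (proposed new method). Dehydrogenation on the C1 side (iodination at C1 followed by loss of HI) may outrun oxygen transfer at C3, so that the ring aromatizes without taking up the second oxygen. Hydroxyl transfer to C1 and iodination of the electron-rich product ring could add to the loss. The fallback uses known chemistry and gives up the late aromatization. It sets out from alcohol 4: Steglich esterification with commercial 2,3-bis(benzyloxy)benzoic acid (EDC·HCl, DMAP, CH2Cl2, rt) should give 16-methylheptadecyl 2,3-bis(benzyloxy)benzoate F1. Hydrogenolysis (H2, 10% Pd/C, EtOAc, rt) should then remove both benzyl groups and come back to the route at 10.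

2. Step 1. Homocoupling of 3 and bromine–magnesium exchange (reduction of the bromide) may compete with cross-coupling, and deprotonated 1 may be too poorly soluble to couple cleanly. The fallback replaces the coupling by a Wittig chain extension and sets out from 1. Heating 1 with PPh3 in MeCN should give (12-hydroxydodecyl)triphenylphosphonium bromide F2. Double deprotonation with NaN(SiMe3)2 (2.1 equiv, THF, −78 °C) and addition of commercial 4-methylpentanal should give (Z)-16-methylheptadec-12-en-1-ol F3; any E isomer converges. Hydrogenation (H2, 10% Pd/C, EtOAc) comes back to the route at 4.

3. Step 2. The exchange may stall if ethanol is not removed efficiently, and the acylketene may dimerize or the keto ester may hydrolyse and decarboxylate with adventitious water. The fallback builds the ring on the long-chain ester instead of exchanging the ester, and sets out from 4 (2 equiv). Acylation with heptanedioyl dichloride (pyridine, CH2Cl2, 0 °C → rt) should give bis(16-methylheptadecyl) heptanedioate F4. Dieckmann cyclization (NaH, toluene, 80 °C; AcOH) comes back to the route at 7 and releases one equivalent of 4 for reuse.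

Further compounds
F1 | step 3 | 16-methylheptadecyl 2,3-bis(benzyloxy)benzoate | CC(C)CCCCCCCCCCCCCCCOC(=O)c1cccc(OCc2ccccc2)c1OCc1ccccc1
F2 | step 1 | (12-hydroxydodecyl)triphenylphosphonium bromide | OCCCCCCCCCCCC[P+](c1ccccc1)(c1ccccc1)c1ccccc1.[Br-]
F3 | step 1 | (Z)-16-methylheptadec-12-en-1-ol | CC(C)CC/C=C\CCCCCCCCCCCO
F4 | step 2 | bis(16-methylheptadecyl) heptanedioate | CC(C)CCCCCCCCCCCCCCCOC(=O)CCCCCC(=O)OCCCCCCCCCCCCCCCC(C)C
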